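## Retrosynthetic overview
1. Last bond made is C2''–aryl. Ring F is carried as a flat, 2,3-unsubstituted chromone, and the (R) centre is set at the end by catalytic asymmetric conjugate addition of 4-hydroxyphenylboronic acid.
2. Key step: both γ-pyranone rings (C of the flavone, F of the chromone) close together from one open-chain precursor. That precursor holds an o-hydroxyaryl 1,3-diketone and an o-hydroxyacetophenone.
3. No aryl–aryl coupling is used. The C3–C6'' bond is bought with 2,4,6-trihydroxybenzaldehyde, whose formyl carbon becomes C3. C3–C4 comes from a diazo/aldehyde formyl C–H insertion and C3–C2 from a Baker–Venkataraman acyl shift.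
4. The 6-linkage is fixed by symmetry. Ring D stays symmetric (2,6-di-OBn, a different group on the 4-O) until the acetyl group enters next to the 4-OH.
5. Ring order: A, B, D and E are bought, C and F form in one operation, and F is saturated last.

Assumption: the hindered C3–C6'' axis is not specified in the SMILES and is treated as freely equilibrating, so only C2'' is controlled.

## Route

Step 1
Reactants: 1 2,4,6-trihydroxybenzaldehyde
Product: 3 2,6-bis(benzyloxy)-4-(methoxymethoxy)benzaldehyde, via 4-O-MOM aldehyde 2 (not isolated)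
Conditions: MOMCl (1.05 equiv), K2CO3, DMF, 0 °C; then BnBr (2.5 equiv), 60 °C, same flask
Reagents that add atoms: chloromethyl methyl ether COCCl; benzyl bromide BrCc1ccccc1
Why: The 4-OH is the most acidic hydroxyl and the only one not hydrogen-bonded to the formyl group, so one equivalent of MOMCl alkylates it first and the two chelated hydroxyls are then benzylated under forcing conditions (sequential Williamson ether synthesis; no stereocentre).

Step 2
Reactants: 4 2-hydroxy-4,6-dimethoxybenzaldehyde; 5 4-methoxybenzoyl chloride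
Product: 6 2-formyl-3,5-dimethoxyphenyl 4-methoxybenzoate
Conditions: aq NaOH, Bu4NHSO4 (cat.), CH2Cl2, 0 °C
Reagents that add atoms: none
Why: Phase-transfer Schotten–Baumann O-acylation parks the anisoyl group on the phenol oxygen next to the future C4 carbonyl and makes the aldehyde more electrophilic (no stereocentre).

Step 3
Reactants: 3 2,6-bis(benzyloxy)-4-(methoxymethoxy)benzaldehyde; 6 2-formyl-3,5-dimethoxyphenyl 4-methoxybenzoate
Product: 10 2-[2,6-bis(benzyloxy)-4-(methoxymethoxy)phenyl]-1-(2-hydroxy-4,6-dimethoxyphenyl)-3-(4-methoxyphenyl)propane-1,3-dione, via tosylhydrazone 7 (not isolated), via aryldiazomethane 8 (not isolated), via keto ester 9 (not isolated)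
Conditions: TsNHNH2, 4 Å MS, 1,4-dioxane, 60 °C; then 6, Cs2CO3, 110 °C; cold aq citric acid quench
Reagents that add atoms: none
Why: Proposed new method: Cs2CO3 turns the tosylhydrazone into the nucleophilic aryldiazomethane (Bamford–Stevens), which adds to the formyl group of 6 and gives benzyl ketone 9 by 1,2-hydride shift with loss of N2 (known base-mediated formyl C–H insertion of tosylhydrazones into aromatic aldehydes), and the same base then enolises the acidic ArCH2C=O position so the neighbouring aryl ester moves to carbon through a six-membered transition state (Baker–Venkataraman rearrangement), so only the merger of the two known reactions in one flask is new, and the new CH centre is enolisable and disappears later.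

Step 4
Reactants: 10 the MOM-protected 1,3-diketone
Product: 12 2-[3-acetyl-2,6-bis(benzyloxy)-4-hydroxyphenyl]-1-(2-hydroxy-4,6-dimethoxyphenyl)-3-(4-methoxyphenyl)propane-1,3-dione, via free phenol 11 (not isolated)
Conditions: (i) 1.25 M HCl/MeOH, 40 °C, evaporate; (ii) AcCl, SnCl4, CH2Cl2, −20 to 0 °C
Reagents that add atoms: acetyl chloride CC(Cl)=O
Why: Acid methanolysis removes only the acetal-type MOM group, and the freed ring D, the most electron-rich arene present and symmetric about its C1–C4 axis, is acetylated at either of its two equivalent positions ortho to the OH (Friedel–Crafts acylation, or O-acylation then Fries shift), so only one regioisomer can form.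

Step 5 (key step)
Reactants: 12 the acetyl phenol diketone
Product: 14 3-[5,7-bis(benzyloxy)-4-oxo-4H-chromen-6-yl]-5,7-dimethoxy-2-(4-methoxyphenyl)-4H-chromen-4-one, via enaminone 13 (not isolated)
Conditions: (i) Me2NCH(OMe)2, toluene, 90 °C, evaporate; (ii) TsOH·H2O (3 equiv), EtOH–toluene, 80 °C
Reagents that add atoms: N,N-dimethylformamide dimethyl acetal COC(OC)N(C)C
Why: DMF-DMA condenses only at the acetyl CH3 because the diketone carbon has a single hydrogen, and acid then closes ring F by addition–elimination of the one free neighbouring OH (enaminone chromone synthesis) and ring C by cyclodehydration of the o-hydroxyaryl 1,3-diketone (flavone synthesis), while the two benzyl ethers flanking the inter-unit bond block the competing benzofuran closure and lock the 6-linkage.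

Step 6
Reactants: 14 the dibenzyl bichromone
Product: 15 3-(5,7-dihydroxy-4-oxo-4H-chromen-6-yl)-5-hydroxy-7-methoxy-2-(4-methoxyphenyl)-4H-chromen-4-one
Conditions: BCl3 (10 equiv), C6HMe5, CH2Cl2, −78 to 0 °C; then H2O
Reagents that add atoms: none
Why: BCl3 cleaves aryl benzyl ethers at low temperature with pentamethylbenzene as cation trap and, through chelation to the C4 carbonyl, removes only the peri 5-OMe, so the 7- and 4'-methyl ethers survive (Lewis-acid ether cleavage, done before any stereocentre exists).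

Step 7
Reactants: 15 the free bichromone; 16 4-hydroxyphenylboronic acid
Product: 17 (2R)-5,7-dihydroxy-6-[5-hydroxy-7-methoxy-2-(4-methoxyphenyl)-4-oxo-4H-chromen-3-yl]-2-(4-hydroxyphenyl)-2,3-dihydro-4H-chromen-4-one
Conditions: Pd(OCOCF3)2 (10 mol %), (S)-t-BuPyOx (12 mol %), NH4PF6 (30 mol %), H2O (5 equiv), ClCH2CH2Cl–CF3CH2OH, 40 °C
Reagents that add atoms: none
Why: In this asymmetric conjugate addition of an arylboronic acid to a chromone under cationic divalent palladium/pyridine-oxazoline catalysis, the tert-butyl group of the (S)-ligand lets the aryl–Pd species insert into only one face of the unsubstituted C2''=C3'' bond (by analogy with the facial sense that gives (R)-3-aryl-3-methylcyclohexanones, here the (2R)-flavanone), water protonates the Pd enolate irreversibly, the tetrasubstituted C2=C3 bond of ring C cannot insert, and the base-free medium avoids racemisation by retro-oxa-Michael opening.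

## Compound list
1 | 2,4,6-trihydroxybenzaldehyde | O=Cc1c(O)cc(O)cc1O | starting material
2 | 2,6-dihydroxy-4-(methoxymethoxy)benzaldehyde | O=Cc1c(O)cc(OCOC)cc1O | intermediate
3 | 2,6-bis(benzyloxy)-4-(methoxymethoxy)benzaldehyde | O=Cc1c(OCc2ccccc2)cc(OCOC)cc1OCc1ccccc1 | intermediate
4 | 2-hydroxy-4,6-dimethoxybenzaldehyde | COc1cc(O)c(C=O)c(OC)c1 | starting material
5 | 4-methoxybenzoyl chloride | COc1ccc(cc1)C(Cl)=O | starting material
6 | 2-formyl-3,5-dimethoxyphenyl 4-methoxybenzoate | COc1ccc(cc1)C(=O)Oc1cc(OC)cc(OC)c1C=O | intermediate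
7 | (E)-N-tosylhydrazone of 3 | Cc1ccc(cc1)S(=O)(=O)N/N=C/c1c(OCc2ccccc2)cc(OCOC)cc1OCc1ccccc1 | intermediate
8 | [2,6-bis(benzyloxy)-4-(methoxymethoxy)phenyl]diazomethane | [N-]=[N+]=Cc1c(OCc2ccccc2)cc(OCOC)cc1OCc1ccccc1 | intermediate
9 | 2-{[2,6-bis(benzyloxy)-4-(methoxymethoxy)phenyl]acetyl}-3,5-dimethoxyphenyl 4-methoxybenzoate | COc1ccc(cc1)C(=O)Oc1cc(OC)cc(OC)c1C(=O)Cc1c(OCc2ccccc2)cc(OCOC)cc1OCc1ccccc1 | intermediate
10 | 2-[2,6-bis(benzyloxy)-4-(methoxymethoxy)phenyl]-1-(2-hydroxy-4,6-dimethoxyphenyl)-3-(4-methoxyphenyl)propane-1,3-dione (racemic, enolisable) | COc1ccc(cc1)C(=O)C(C(=O)c1c(O)cc(OC)cc1OC)c1c(OCc2ccccc2)cc(OCOC)cc1OCc1ccccc1 | intermediate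
11 | 2-[2,6-bis(benzyloxy)-4-hydroxyphenyl]-1-(2-hydroxy-4,6-dimethoxyphenyl)-3-(4-methoxyphenyl)propane-1,3-dione | COc1ccc(cc1)C(=O)C(C(=O)c1c(O)cc(OC)cc1OC)c1c(OCc2ccccc2)cc(O)cc1OCc1ccccc1 | intermediate
12 | 2-[3-acetyl-2,6-bis(benzyloxy)-4-hydroxyphenyl]-1-(2-hydroxy-4,6-dimethoxyphenyl)-3-(4-methoxyphenyl)propane-1,3-dione | COc1ccc(cc1)C(=O)C(C(=O)c1c(O)cc(OC)cc1OC)c1c(OCc2ccccc2)cc(O)c(C(C)=O)c1OCc1ccccc1 | intermediate
13 | (E)-3-(dimethylamino)acryloyl analogue of 12 (enaminone) | COc1ccc(cc1)C(=O)C(C(=O)c1c(O)cc(OC)cc1OC)c1c(OCc2ccccc2)cc(O)c(C(=O)/C=C/N(C)C)c1OCc1ccccc1 | intermediate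
14 | 3-[5,7-bis(benzyloxy)-4-oxo-4H-chromen-6-yl]-5,7-dimethoxy-2-(4-methoxyphenyl)-4H-chromen-4-one | COc1ccc(cc1)-c1oc2cc(OC)cc(OC)c2c(=O)c1-c1c(OCc2ccccc2)cc2occc(=O)c2c1OCc1ccccc1 | intermediate
15 | 3-(5,7-dihydroxy-4-oxo-4H-chromen-6-yl)-5-hydroxy-7-methoxy-2-(4-methoxyphenyl)-4H-chromen-4-one | COc1ccc(cc1)-c1oc2cc(OC)cc(O)c2c(=O)c1-c1c(O)cc2occc(=O)c2c1O | intermediate
16 | 4-hydroxyphenylboronic acid | OB(O)c1ccc(O)cc1 | starting material
17 | (2R)-5,7-dihydroxy-6-[5-hydroxy-7-methoxy-2-(4-methoxyphenyl)-4-oxo-4H-chromen-3-yl]-2-(4-hydroxyphenyl)-2,3-dihydro-4H-chromen-4-one | COc1ccc(-c2oc3cc(OC)cc(O)c3c(=O)c2-c2c(O)cc3c(c2O)C(=O)C[C@H](c2ccc(O)cc2)O3)cc1 | target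

## Step count and risks
Total step count: 7. Longest linear sequence: 6 (steps 1, 3, 4, 5, 6, 7).

**Step 3.**
- Risk: both partners are hindered and electron-rich. Aryl migration instead of hydride shift, azine or stilbene formation, and attack of the hydrazone anion on the aryl ester can all compete.
- Fallback: it sets out from 3 and comes back at 14. Hydrazone 7 is coupled with plain, unhindered 4-methoxybenzaldehyde to give the benzyl ketone F1. Regitz diazo transfer (p-ABSA, DBU) gives the aryl diazoketone F2. Formyl C–H activation of salicylaldehyde 4 with [Cp*RhCl2]2/AgSbF6, carbene insertion of F2 and cyclodehydration in the same flask give the MOM-protected 3-arylflavone F3. The chemistry of steps 4 and 5 applied to F3 then leads through the phenol F4, the acetyl phenol F5 and the enaminone F6 to 14.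

**Step 4.**
- Risk: SnCl4 may strip the benzyl ether next to the new acetyl group, or acylate ring A or the diketone. Early closure of ring C here would be harmless.
- Fallback: it sets out from 10 and comes back at 14. It builds ring F oxygen-first instead of carbon-first. Phenol 11 is isolated and added (DABCO cat.) to tert-butyl propiolate to give the aryloxyacrylate F7. Trifluoroacetic acid frees the aryloxyacrylic acid F8. Trifluoroacetic anhydride in the same flask then closes ring F by intramolecular Friedel–Crafts acylation at either of the two equivalent positions, while the acid closes ring C, giving 14 again in one double ring closure.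

**Step 7.**
- Risk: the electron-rich boronic acid may lower the ee, the polyphenol may bind palladium, and protodeboronation may compete.
- Fallback: it sets out from 15 and comes back at 17. The only non-chelated hydroxyl is benzylated (BnBr, 1 equiv, K2CO3) to give the 7''-benzyl ether F9. A base-free rhodium/chiral diene 1,4-addition ([RhCl(C2H4)2]2 with the antipode of 2,5-diphenylbicyclo[2.2.2]octa-2,5-diene that gives the R product) of 4-(benzyloxy)phenylboronic acid gives the dibenzyl flavanone F10. Neutral hydrogenolysis (H2, Pd/C, EtOAc) then gives 17.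

Further compounds
F1 | step 3 | 2-[2,6-bis(benzyloxy)-4-(methoxymethoxy)phenyl]-1-(4-methoxyphenyl)ethan-1-one | COc1ccc(cc1)C(=O)Cc1c(OCc2ccccc2)cc(OCOC)cc1OCc1ccccc1
F2 | step 3 | 2-[2,6-bis(benzyloxy)-4-(methoxymethoxy)phenyl]-2-diazo-1-(4-methoxyphenyl)ethan-1-one | COc1ccc(cc1)C(=O)C(=[N+]=[N-])c1c(OCc2ccccc2)cc(OCOC)cc1OCc1ccccc1
F3 | step 3 | 3-[2,6-bis(benzyloxy)-4-(methoxymethoxy)phenyl]-5,7-dimethoxy-2-(4-methoxyphenyl)-4H-chromen-4-one | COc1ccc(cc1)-c1oc2cc(OC)cc(OC)c2c(=O)c1-c1c(OCc2ccccc2)cc(OCOC)cc1OCc1ccccc1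
F4 | step 3 | 3-[2,6-bis(benzyloxy)-4-hydroxyphenyl]-5,7-dimethoxy-2-(4-methoxyphenyl)-4H-chromen-4-one | COc1ccc(cc1)-c1oc2cc(OC)cc(OC)c2c(=O)c1-c1c(OCc2ccccc2)cc(O)cc1OCc1ccccc1
F5 | step 3 | 3-[3-acetyl-2,6-bis(benzyloxy)-4-hydroxyphenyl]-5,7-dimethoxy-2-(4-methoxyphenyl)-4H-chromen-4-one | COc1ccc(cc1)-c1oc2cc(OC)cc(OC)c2c(=O)c1-c1c(OCc2ccccc2)cc(O)c(C(C)=O)c1OCc1ccccc1
F6 | step 3 | (E)-3-(dimethylamino)acryloyl analogue of F5 | COc1ccc(cc1)-c1oc2cc(OC)cc(OC)c2c(=O)c1-c1c(OCc2ccccc2)cc(O)c(C(=O)/C=C/N(C)C)c1OCc1ccccc1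
F7 | step 4 | tert-butyl (E)-3-{3,5-bis(benzyloxy)-4-[1-(2-hydroxy-4,6-dimethoxyphenyl)-3-(4-methoxyphenyl)-1,3-dioxopropan-2-yl]phenoxy}acrylate | COc1ccc(cc1)C(=O)C(C(=O)c1c(O)cc(OC)cc1OC)c1c(OCc2ccccc2)cc(O/C=C/C(=O)OC(C)(C)C)cc1OCc1ccccc1
F8 | step 4 | (E)-3-{3,5-bis(benzyloxy)-4-[1-(2-hydroxy-4,6-dimethoxyphenyl)-3-(4-methoxyphenyl)-1,3-dioxopropan-2-yl]phenoxy}acrylic acid | COc1ccc(cc1)C(=O)C(C(=O)c1c(O)cc(OC)cc1OC)c1c(OCc2ccccc2)cc(O/C=C/C(=O)O)cc1OCc1ccccc1
F9 | step 7 | 3-[7-(benzyloxy)-5-hydroxy-4-oxo-4H-chromen-6-yl]-5-hydroxy-7-methoxy-2-(4-methoxyphenyl)-4H-chromen-4-one | COc1ccc(cc1)-c1oc2cc(OC)cc(O)c2c(=O)c1-c1c(OCc2ccccc2)cc2occc(=O)c2c1O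
F10 | step 7 | (2R)-7-(benzyloxy)-2-[4-(benzyloxy)phenyl]-5-hydroxy-6-[5-hydroxy-7-methoxy-2-(4-methoxyphenyl)-4-oxo-4H-chromen-3-yl]-2,3-dihydro-4H-chromen-4-one | COc1ccc(-c2oc3cc(OC)cc(O)c3c(=O)c2-c2c(OCc4ccccc4)cc3c(c2O)C(=O)C[C@H](c2ccc(OCc4ccccc4)cc2)O3)cc1
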